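**Retrosynthetic overview**

1. Target 17 ⇒ bromo-enal 14 by one chromium-mediated intramolecular 2-(methoxycarbonyl)allylation: this forms C1–C2, sets C1 and C2, closes the 14-membered ring and then the lactone (ring order: epoxide, carbocycle, lactone).
2. 14 ⇒ homoallylic acetate 12 by cross-metathesis with methyl 2-(bromomethyl)acrylate (C1=C15).
3. 12 ⇒ epoxy aldehyde 6 by reagent-controlled allylboration (C13–C14, sets C13), then ester-to-enal adjustment and acetylation.
4. 6 ⇒ ethyl (2E,6Z)-farnesoate 3 by SeO2 allylic oxidation and Sharpless epoxidation (sets C11 and C12).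
5. 3 ⇒ nerylacetone 1 by Horner–Wadsworth–Emmons olefination; nerylacetone supplies the 7Z olefin. No metathesis ring closure, no late methylenation and no late epoxidation is used.

Assumption: compounds 1, 2, 7 (1 M in pentane, the antipode derived from (−)-α-pinene) and 13 are bought; locants C1–C20 in the text follow cembrane numbering (C1–C14 ring, C15–C17 methylene-lactone carbons, target = 1S,2S,3E,7Z,11S,12R,13R).

**Step 1**
Reactants: 1 nerylacetone [(5Z)-6,10-dimethylundeca-5,9-dien-2-one]; 2 triethyl phosphonoacetate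
Product: 3 ethyl (2E,6Z)-3,7,11-trimethyldodeca-2,6,10-trienoate
Conditions: NaH, THF, 0 °C to rt; (2E) isomer isolated on silica gel
Reagents that add atoms: triethyl phosphonoacetate (2), CCOC(=O)CP(=O)(OCC)OCC
Why: Horner–Wadsworth–Emmons olefination of the methyl ketone gives mainly the (2E)-enoate (about 4:1, the 2Z isomer is removed by chromatography) and leaves the (Z)-olefin of nerylacetone, the future 7Z bond, untouched.

**Step 2**
Reactants: 3 ethyl (2E,6Z)-3,7,11-trimethyldodeca-2,6,10-trienoate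
Product: 4 ethyl (2E,6Z,10E)-12-hydroxy-3,7,11-trimethyldodeca-2,6,10-trienoate
Conditions: SeO2 (0.3 equiv), t-BuOOH (3 equiv), salicylic acid (0.1 equiv), CH2Cl2, 0 °C to rt
Reagents that add atoms: tert-butyl hydroperoxide, CC(C)(C)OO
Why: Catalytic SeO2 allylic oxidation (ene reaction, then [2,3]-shift) attacks the electron-rich terminal isopropylidene at its (E)-methyl group and gives the (10E)-allylic alcohol; the enoate olefin is deactivated.

**Step 3**
Reactants: 4 ethyl (2E,6Z,10E)-12-hydroxy-3,7,11-trimethyldodeca-2,6,10-trienoate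
Product: 5 ethyl (2E,6Z)-9-[(2S,3S)-3-(hydroxymethyl)-3-methyloxiran-2-yl]-3,7-dimethylnona-2,6-dienoate
Conditions: Ti(OiPr)4 (10 mol%), L-(+)-diethyl tartrate (12 mol%), t-BuOOH, 4 Å MS, CH2Cl2, −20 °C
Reagents that add atoms: tert-butyl hydroperoxide, CC(C)(C)OO
Why: Sharpless asymmetric epoxidation is directed by the allylic hydroxyl to C11=C12 only, and L-(+)-tartrate gives the (2S,3S)-epoxy alcohol, which is the trans 11S,12-configured epoxide of the target.

**Step 4**
Reactants: 5 ethyl (2E,6Z)-9-[(2S,3S)-3-(hydroxymethyl)-3-methyloxiran-2-yl]-3,7-dimethylnona-2,6-dienoate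
Product: 6 ethyl (2E,6Z)-9-[(2S,3R)-3-formyl-3-methyloxiran-2-yl]-3,7-dimethylnona-2,6-dienoate
Conditions: PhI(OAc)2 (1.2 equiv), TEMPO (10 mol%), CH2Cl2, rt
Reagents that add atoms: none
Why: TEMPO/PhI(OAc)2 oxidation (oxoammonium mechanism) converts the primary alcohol to the aldehyde without touching epoxide or olefins; the α-carbon is quaternary and cannot epimerise.

**Step 5**
Reactants: 6 ethyl (2E,6Z)-9-[(2S,3R)-3-formyl-3-methyloxiran-2-yl]-3,7-dimethylnona-2,6-dienoate; 7 (+)-B-allyldiisopinocampheylborane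
Product: 9 ethyl (2E,6Z)-9-{(2S,3S)-3-[(1R)-1-hydroxybut-3-en-1-yl]-3-methyloxiran-2-yl}-3,7-dimethylnona-2,6-dienoate, via diisopinocampheylborinate ester 8 (not isolated)
Conditions: 7 (1.5 equiv), Et2O, −78 °C; then aq NaOAc, 30% H2O2, rt
Reagents that add atoms: (+)-B-allyldiisopinocampheylborane (7), C=CCB([C@H]1C[C@H]2C[C@@H]([C@@H]1C)C2(C)C)[C@H]1C[C@H]2C[C@@H]([C@@H]1C)C2(C)C
Why: Brown asymmetric allylboration through a closed chair transition state adds allyl to the Re face of the aldehyde under reagent control and sets C13 as R (threo to the epoxide); the minor 13S epimer is removed by chromatography and the enoate is inert.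

**Step 6**
Reactants: 9 ethyl (2E,6Z)-9-{(2S,3S)-3-[(1R)-1-hydroxybut-3-en-1-yl]-3-methyloxiran-2-yl}-3,7-dimethylnona-2,6-dienoate
Product: 10 (2E,6Z)-9-{(2S,3S)-3-[(1R)-1-hydroxybut-3-en-1-yl]-3-methyloxiran-2-yl}-3,7-dimethylnona-2,6-dien-1-ol
Conditions: i-Bu2AlH (3.5 equiv), CH2Cl2, −78 °C; aq potassium sodium tartrate work-up
Reagents that add atoms: none
Why: 1,2-Reduction of the α,β-unsaturated ester by the aluminium hydride gives the allylic alcohol; at −78 °C the epoxide and the olefins are not touched.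

**Step 7**
Reactants: 10 (2E,6Z)-9-{(2S,3S)-3-[(1R)-1-hydroxybut-3-en-1-yl]-3-methyloxiran-2-yl}-3,7-dimethylnona-2,6-dien-1-ol
Product: 11 (2E,6Z)-9-{(2S,3S)-3-[(1R)-1-hydroxybut-3-en-1-yl]-3-methyloxiran-2-yl}-3,7-dimethylnona-2,6-dienal
Conditions: MnO2 (15 equiv), CH2Cl2, rt
Reagents that add atoms: none
Why: MnO2 oxidises only the allylic primary alcohol, giving the C2 enal with retention of the 3E geometry and leaving the secondary C13 hydroxyl free.

**Step 8**
Reactants: 11 (2E,6Z)-9-{(2S,3S)-3-[(1R)-1-hydroxybut-3-en-1-yl]-3-methyloxiran-2-yl}-3,7-dimethylnona-2,6-dienal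
Product: 12 (1R)-1-{(2R,3S)-3-[(3Z,7E)-3,7-dimethyl-9-oxonona-3,7-dien-1-yl]-2-methyloxiran-2-yl}but-3-en-1-yl acetate
Conditions: Ac2O, pyridine, DMAP (cat.), CH2Cl2, 0 °C to rt
Reagents that add atoms: acetic anhydride, CC(=O)OC(C)=O
Why: DMAP-catalysed acylation installs the C13 acetate of the target with retention and removes the only free hydroxyl before the metal-mediated steps.

**Step 9**
Reactants: 12 (1R)-1-{(2R,3S)-3-[(3Z,7E)-3,7-dimethyl-9-oxonona-3,7-dien-1-yl]-2-methyloxiran-2-yl}but-3-en-1-yl acetate; 13 methyl 2-(bromomethyl)prop-2-enoate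
Product: 14 methyl (2Z,5R)-5-acetoxy-2-(bromomethyl)-5-{(2R,3S)-3-[(3Z,7E)-3,7-dimethyl-9-oxonona-3,7-dien-1-yl]-2-methyloxiran-2-yl}pent-2-enoate
Conditions: second-generation Hoveyda–Grubbs catalyst [RuCl2(H2IMes)(=CH-C6H4-2-OiPr)] (10 mol%), 13 (5 equiv), CH2Cl2, 40 °C
Reagents that add atoms: methyl 2-(bromomethyl)prop-2-enoate (13), C=C(CBr)C(=O)OC
Why: Olefin cross-metathesis joins the terminal alkene to the 1,1-disubstituted acrylate; the trisubstituted olefins and the enal are too hindered to compete. The isomer with the chain trans to the ester (2Z) is formed, which is the geometry needed for a cis-lactone.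

**Step 10**
Reactants: 14 methyl (2Z,5R)-5-acetoxy-2-(bromomethyl)-5-{(2R,3S)-3-[(3Z,7E)-3,7-dimethyl-9-oxonona-3,7-dien-1-yl]-2-methyloxiran-2-yl}pent-2-enoate
Product: 17 (1S,2S,3E,7Z,11S,12R,13R)-13-acetoxy-11,12-epoxycembra-3,7,15(17)-trien-16,2-olide, via allylchromium species 15 (not isolated), via seco hydroxy ester 16 (not isolated)
Conditions: CrCl2 (4 equiv), C2-symmetric 3,6-diphenyl-1,8-bis(4-isopropyl-4,5-dihydrooxazol-2-yl)-9H-carbazole (4.4 equiv, used as whichever enantiomer delivers the 1S,2S product), 1,8-bis(dimethylamino)naphthalene (4.4 equiv), THF, rt; 14 added by syringe pump to 2 mM; aq NaHCO3/serine work-up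
Reagents that add atoms: none
Why: Proposed new method: a ligand-controlled intramolecular Nozaki–Hiyama 2-(alkoxycarbonyl)allylation in which divalent chromium inserts into the allylic C–Br bond, the (Z)-allylchromium adds through C1 to the tethered enal in a Zimmerman–Traxler chair that makes C1/C2 syn (hence the cis-lactone), the carbazole bis(oxazoline) ligand on chromium selects the Re face of the aldehyde (1S,2S), and the chromium alkoxide then closes the lactone on the methyl ester; the closest known reactions are the intermolecular chromium-catalysed asymmetric 2-(alkoxycarbonyl)allylation of aldehydes to α-methylene-γ-butyrolactones and substrate-controlled Nozaki–Hiyama macrocyclisations to germacranolide and cembranoid lactones.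

**Compound list**

1 | nerylacetone, (5Z)-6,10-dimethylundeca-5,9-dien-2-one | CC(=O)CC/C=C(/C)CCC=C(C)C | starting material
2 | triethyl phosphonoacetate | CCOC(=O)CP(=O)(OCC)OCC | starting material
3 | ethyl (2E,6Z)-3,7,11-trimethyldodeca-2,6,10-trienoate | CCOC(=O)/C=C(\C)CC/C=C(/C)CCC=C(C)C | intermediate
4 | ethyl (2E,6Z,10E)-12-hydroxy-3,7,11-trimethyldodeca-2,6,10-trienoate | CCOC(=O)/C=C(\C)CC/C=C(/C)CC/C=C(\C)CO | intermediate
5 | ethyl (2E,6Z)-9-[(2S,3S)-3-(hydroxymethyl)-3-methyloxiran-2-yl]-3,7-dimethylnona-2,6-dienoate | CCOC(=O)/C=C(\C)CC/C=C(/C)CC[C@@H]1O[C@@]1(C)CO | intermediate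
6 | ethyl (2E,6Z)-9-[(2S,3R)-3-formyl-3-methyloxiran-2-yl]-3,7-dimethylnona-2,6-dienoate | CCOC(=O)/C=C(\C)CC/C=C(/C)CC[C@@H]1O[C@@]1(C)C=O | intermediate
7 | (+)-B-allyldiisopinocampheylborane (from (−)-α-pinene) | C=CCB([C@H]1C[C@H]2C[C@@H]([C@@H]1C)C2(C)C)[C@H]1C[C@H]2C[C@@H]([C@@H]1C)C2(C)C | starting material
8 | diisopinocampheylborinate ester of 9 (O–B at C13) | CCOC(=O)/C=C(\C)CC/C=C(/C)CC[C@@H]1O[C@@]1(C)[C@H](OB([C@H]2C[C@H]3C[C@@H]([C@@H]2C)C3(C)C)[C@H]2C[C@H]3C[C@@H]([C@@H]2C)C3(C)C)CC=C | intermediate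
9 | ethyl (2E,6Z)-9-{(2S,3S)-3-[(1R)-1-hydroxybut-3-en-1-yl]-3-methyloxiran-2-yl}-3,7-dimethylnona-2,6-dienoate | CCOC(=O)/C=C(\C)CC/C=C(/C)CC[C@@H]1O[C@@]1(C)[C@H](O)CC=C | intermediate
10 | (2E,6Z)-9-{(2S,3S)-3-[(1R)-1-hydroxybut-3-en-1-yl]-3-methyloxiran-2-yl}-3,7-dimethylnona-2,6-dien-1-ol | OC/C=C(\C)CC/C=C(/C)CC[C@@H]1O[C@@]1(C)[C@H](O)CC=C | intermediate
11 | (2E,6Z)-9-{(2S,3S)-3-[(1R)-1-hydroxybut-3-en-1-yl]-3-methyloxiran-2-yl}-3,7-dimethylnona-2,6-dienal | O=C/C=C(\C)CC/C=C(/C)CC[C@@H]1O[C@@]1(C)[C@H](O)CC=C | intermediate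
12 | (1R)-1-{(2R,3S)-3-[(3Z,7E)-3,7-dimethyl-9-oxonona-3,7-dien-1-yl]-2-methyloxiran-2-yl}but-3-en-1-yl acetate | O=C/C=C(\C)CC/C=C(/C)CC[C@@H]1O[C@@]1(C)[C@H](OC(C)=O)CC=C | intermediate
13 | methyl 2-(bromomethyl)prop-2-enoate | C=C(CBr)C(=O)OC | starting material
14 | methyl (2Z,5R)-5-acetoxy-2-(bromomethyl)-5-{(2R,3S)-3-[(3Z,7E)-3,7-dimethyl-9-oxonona-3,7-dien-1-yl]-2-methyloxiran-2-yl}pent-2-enoate | O=C/C=C(\C)CC/C=C(/C)CC[C@@H]1O[C@@]1(C)[C@H](OC(C)=O)C/C=C(\CBr)C(=O)OC | intermediate
15 | allylchromium dichloride derived from 14 (Cr on C17, supporting ligand omitted) | O=C/C=C(\C)CC/C=C(/C)CC[C@@H]1O[C@@]1(C)[C@H](OC(C)=O)C/C=C(\C[Cr](Cl)Cl)C(=O)OC | intermediate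
16 | methyl 2-[(1S,2S,3E,7Z,11S,12R,13R)-13-acetoxy-11,12-epoxy-2-hydroxy-4,8,12-trimethylcyclotetradeca-3,7-dien-1-yl]prop-2-enoate (formed as its chromium alkoxide) | O[C@H]1/C=C(\C)CC/C=C(/C)CC[C@@H]2O[C@@]2(C)[C@H](OC(C)=O)C[C@H]1C(=C)C(=O)OC | intermediate
17 | (1S,2S,3E,7Z,11S,12R,13R)-13-acetoxy-11,12-epoxycembra-3,7,15(17)-trien-16,2-olide (CNP0146076.3) | C=C1C(=O)O[C@H]2/C=C(\C)CC/C=C(/C)CC[C@@H]3O[C@@]3(C)[C@H](OC(C)=O)C[C@@H]12 | target

**Step count and risks**

Total step count: 10. Longest linear sequence: 10 steps (1 to 17).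

Three steps most likely to fail:

Step 10 (macrocyclisation and lactonisation). Ring closure competes with oligomerisation. The face selection relative to the remote C13 and epoxide centres rests on a ligand whose sense of induction is untested in an intramolecular case (both antipodes are equally accessible). The epoxide and acetate are also exposed to trivalent chromium. The fallback sets out from 14 and comes back at 16. Bromide is exchanged for boron with bis(pinacolato)diboron and Pd2(dba)3 (zerovalent palladium, THF, 50 °C), giving the pinacol allylboronate methyl (2E,5R)-5-acetoxy-5-{(2R,3S)-3-[(3Z,7E)-3,7-dimethyl-9-oxonona-3,7-dien-1-yl]-2-methyloxiran-2-yl}-2-[(4,4,5,5-tetramethyl-1,3,2-dioxaborolan-2-yl)methyl]pent-2-enoate F1. F1 is cyclised without any metal by intramolecular allylboration in dilute toluene (1 mM, 60–80 °C) under catalysis by the chiral phosphoric acid (R)-TRIP. Its closed chair transition state again turns the alkene geometry into the syn C1/C2 pair, while the Brønsted acid, not chromium, selects the aldehyde face. Hydrolytic work-up of the O-boryl product gives 16, which lactonises to 17.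

Step 9 (cross-metathesis). The acrylate partner is electron-poor, 1,1-disubstituted and carries an allylic bromide, so turnover may be poor, and the ruthenium alkylidene could engage the C7=C8 olefin. The fallback sets out from 12 and comes back at 14. Metathesis is run instead with methyl 2-(hydroxymethyl)acrylate, whose free allylic hydroxyl assists the catalyst and keeps halide away from ruthenium, giving the allylic alcohol methyl (2E,5R)-5-acetoxy-2-(hydroxymethyl)-5-{(2R,3S)-3-[(3Z,7E)-3,7-dimethyl-9-oxonona-3,7-dien-1-yl]-2-methyloxiran-2-yl}pent-2-enoate F2. The bromide is then introduced by Appel substitution (CBr4, PPh3, CH2Cl2, 0 °C) to give 14, so the halide is installed after, not during, formation of the C1=C15 bond.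

Step 5 (allylboration). The reagent must override the intrinsic facial bias of the α-quaternary epoxy aldehyde, which is expected to favour the erythro (13S) adduct, so the diastereomer ratio may be modest. The fallback sets out from 5 and comes back at 9, with no new compound. Epoxy alcohol 5 is allylated directly at the alcohol oxidation level by transfer-hydrogenative carbonyl allylation: [Ir(cod)Cl]2, BINAP (the antipode that delivers 13R, chosen on a model epoxy alcohol), 4-chloro-3-nitrobenzoic acid, Cs2CO3, allyl acetate, THF, 100 °C. The cyclometalated π-allyliridium catalyst dehydrogenates 5 to 6 in the flask and adds the allyl group under catalyst control.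

**Further compounds**

F1 | step 10 | methyl (2E,5R)-5-acetoxy-5-{(2R,3S)-3-[(3Z,7E)-3,7-dimethyl-9-oxonona-3,7-dien-1-yl]-2-methyloxiran-2-yl}-2-[(4,4,5,5-tetramethyl-1,3,2-dioxaborolan-2-yl)methyl]pent-2-enoate | O=C/C=C(\C)CC/C=C(/C)CC[C@@H]1O[C@@]1(C)[C@H](OC(C)=O)C/C=C(\CB1OC(C)(C)C(C)(C)O1)C(=O)OC
F2 | step 9 | methyl (2E,5R)-5-acetoxy-2-(hydroxymethyl)-5-{(2R,3S)-3-[(3Z,7E)-3,7-dimethyl-9-oxonona-3,7-dien-1-yl]-2-methyloxiran-2-yl}pent-2-enoate | O=C/C=C(\C)CC/C=C(/C)CC[C@@H]1O[C@@]1(C)[C@H](OC(C)=O)C/C=C(\CO)C(=O)OC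
F0 | step 5 | none | none
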